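**Plan** (germacrane numbering: ring C1–C10, C11–C13 on C7, C14 on C10, C15 on C4)

- Retrosynthesis: the 4,5-oxirane goes back to the C4=C5 alkene of an allylic alcohol, the three esters are cut at oxygen, then C2–C3 is cut. C2–C3 joins the allylic ends of C1=C10 and C4=C5 in the ten-membered ring, the cyclodeca-1,5-diene pattern of a [3,3] shift, so cutting it re-forms C5–C10 and leaves a cyclohexane C5–C10.
- That cyclohexane is (R)-carvone (ring = C5–C10, ring methyl = C14, isopropenyl = C11–C13). Forward, vinyl (C1–C2) adds to the carbonyl carbon C5 and is moved to C10 by a semipinacol shift of a spiro-oxirane built from the ring methyl, which also gives O-14 and returns the C5 ketone.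
- C3–C4–C15 enters as a 2-bromoacrolein acetal on O-14 and is closed onto C5 (six-membered, necessarily cis-fused ring), so the two alkenyl groups are trans-diequatorial. The anionic oxy-Cope shift then opens the cyclohexane to the ten-membered ring.
- The enolate is fixed as triflate and reduced; the acetal is opened to the C15 enal, which keeps O-14 and O-15 apart for acylation. C12 is acetoxylated via the allylic chloride; enal reduction and epoxidation finish.
- Stereochemistry: C7 from (R)-carvone; C9 from a hydroxyl-directed epoxidation; both ring-alkene geometries from the chair transition state; C4/C5 from the titanium–tartrate epoxidation; C2'/C3' from a syn-aldol with an (R)-oxazolidinone.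

Key step: step 9

Assumption: the acetal carbon C15 in compounds 9–17 is a temporary stereocentre removed in step 12; it is carried as both epimers and written without configuration.

**Step 1**
Reactants: 1 (R)-(−)-carvone
Product: 2 (1S,5R)-1-ethenyl-2-methyl-5-(prop-1-en-2-yl)cyclohex-2-en-1-ol
Conditions: CH2=CHMgBr, THF, −78 to 0 °C; then H2O
Reagents that add atoms: vinylmagnesium bromide, C=C[Mg]Br
Why: Grignard 1,2-addition to the enone carbonyl; axial attack anti to the pseudo-equatorial isopropenyl group should set the C5 carbinol with vinyl trans and OH cis to that group.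

**Step 2**
Reactants: 2
Product: 3 (1S,2S,4R,6S)-2-ethenyl-1-methyl-4-(prop-1-en-2-yl)-7-oxabicyclo[4.1.0]heptan-2-ol
Conditions: VO(acac)2 (cat.), t-BuOOH, CH2Cl2, 0 °C to rt
Reagents that add atoms: tert-butyl hydroperoxide, CC(C)(C)OO
Why: Hydroxyl-directed vanadium-catalysed epoxidation of the cyclic allylic alcohol delivers oxygen to the trisubstituted ring alkene on the OH face (vinyl and isopropenyl are less reactive), which sets the future C9–O bond cis to the C7 substituent.

**Step 3**
Reactants: 3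
Product: 4 (1S,3S,5R)-1-ethenyl-2-methylidene-5-(prop-1-en-2-yl)cyclohexane-1,3-diol
Conditions: LiN(iPr)2 (excess), Et2O, 0 °C to reflux; then H2O
Reagents that add atoms: none
Why: Base-induced isomerisation of an epoxide to an allylic alcohol (syn β-elimination); only the C14 methyl and C8 carry β-hydrogens, and removal of the less hindered methyl proton should give the exocyclic alkene with the C9–O configuration retained.

**Step 4**
Reactants: 4
Product: 5 (1S,3S,5R)-3-(tert-butyldimethylsilyloxy)-1-ethenyl-2-methylidene-5-(prop-1-en-2-yl)cyclohexan-1-ol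
Conditions: t-BuMe2SiCl, imidazole, DMF, rt
Reagents that add atoms: tert-butyldimethylsilyl chloride, CC(C)(C)[Si](C)(C)Cl
Why: Silyl ether formation on the secondary allylic alcohol only, leaving the hindered tertiary alcohol free to direct and drive the next two steps.

**Step 5**
Reactants: 5
Product: 6 (3S,4S,6R,8S)-8-(tert-butyldimethylsilyloxy)-4-ethenyl-6-(prop-1-en-2-yl)-1-oxaspiro[2.5]octan-4-ol
Conditions: VO(acac)2 (cat.), t-BuOOH, CH2Cl2, 0 °C
Reagents that add atoms: tert-butyl hydroperoxide, CC(C)(C)OO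
Why: Second hydroxyl-directed vanadium-catalysed epoxidation, now of the exocyclic 1,1-disubstituted alkene, should place the spiro-oxirane oxygen on the face of the C5 hydroxyl and anti to the axial vinyl group.

**Step 6**
Reactants: 6
Product: 7 (2S,3S,5R)-3-(tert-butyldimethylsilyloxy)-2-ethenyl-2-(hydroxymethyl)-5-(prop-1-en-2-yl)cyclohexan-1-one
Conditions: BF3·OEt2 (cat.), CH2Cl2, −78 °C
Reagents that add atoms: none
Why: Lewis-acid semipinacol rearrangement of a 2,3-epoxy alcohol; the axial vinyl group on C5 is antiperiplanar to the breaking C10–O bond and migrates with inversion at C10 while the carbinol becomes the ketone, which sets the quaternary centre (vinyl trans, CH2OH cis to the C9 silyloxy group).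

**Step 7**
Reactants: 7; 8 2-bromoacrolein diethyl acetal (2-bromo-3,3-diethoxyprop-1-ene)
Product: 9 (2S,3S,5R)-2-{[(2-bromo-1-ethoxyprop-2-en-1-yl)oxy]methyl}-3-(tert-butyldimethylsilyloxy)-2-ethenyl-5-(prop-1-en-2-yl)cyclohexan-1-one
Conditions: 8 (excess), pyridinium p-toluenesulfonate (cat.), toluene, 40 °C, reduced pressure
Reagents that add atoms: none
Why: Acid-catalysed transacetalisation, driven by excess 8 and removal of ethanol, attaches the C3–C4–C15 unit to O-14 as a mixed acetal.

**Step 8**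
Reactants: 9
Product: 11 (4aS,6R,8S,8aS)-8-(tert-butyldimethylsilyloxy)-3-ethoxy-8a-ethenyl-4-methylidene-6-(prop-1-en-2-yl)octahydro-1H-isochromen-4a-ol, via alkenylchromium dichloride 10 (not isolated)
Conditions: CrCl2 (excess), NiCl2 (cat.), DMF, rt to 50 °C; then H2O
Reagents that add atoms: none
Why: Intramolecular Nozaki–Hiyama–Kishi addition of the alkenylchromium species to the ketone closes a six-membered ring that can only be cis-fused, so C4 enters cis to C14 and trans to the vinyl group and thereby sets the C5 carbinol.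

**Step 9**
Reactants: 11
Product: 14 (1(10)E,4E,7R,9S)-9-(tert-butyldimethylsilyloxy)-15-ethoxy-14,15-epoxygermacra-1(10),4,11(13)-trien-5-yl trifluoromethanesulfonate, via potassium alkoxide 12 (not isolated), via potassium enolate 13 (not isolated)
Conditions: KN(SiMe3)2, 18-crown-6, THF, −20 °C to rt; then PhNTf2, −78 °C
Reagents that add atoms: N-phenylbis(trifluoromethanesulfonimide), O=S(=O)(N(c1ccccc1)S(=O)(=O)C(F)(F)F)C(F)(F)F
Why: Deprotonation gives alkoxide 12, whose C3=C4–C5(O−)–C10–C1=C2 array undergoes the anionic oxy-Cope [3,3] shift (closest known type: ring expansion of trans-1,2-dialkenylcyclohexanols to cyclodec-5-enones), breaking C5–C10 and forming C2–C3. The ten-membered carbocycle arises by four-atom ring expansion of the cyclohexane through a six-centre chair transition state, and the acetal ring grows from six to eight members in the same event. No sp3 centre is created; the two new double bonds are set by the chair, in which C6 and C9 are pseudo-equatorial because the alkenyl groups are trans-diequatorial on a cyclohexane chair that also holds the C7 and C9 substituents equatorial, so C9 ends trans to C2 and C6 trans to C3. The step needs this ring-E,E geometry and a regiodefined enolate, and both are secured by the cis-fused acetal ring, which fixes C4 cis to C14. Enolate 13 is intercepted cold by PhNTf2 before proton exchange or loss of a C15 alkoxide, which stores the C4=C5 geometry in triflate 14.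

**Step 10**
Reactants: 14
Product: 15 (1(10)E,4Z,7S,9S)-9-(tert-butyldimethylsilyloxy)-15-ethoxy-14,15-epoxygermacra-1(10),4,11(13)-triene
Conditions: Pd(OAc)2 (cat.), PPh3, HCO2H, Bu3N, DMF, 60 °C
Reagents that add atoms: none
Why: Palladium-catalysed formate reduction of the enol triflate (oxidative addition, hydride transfer, reductive elimination) replaces OTf by H with retention of alkene geometry; no allylic ester is present at this stage.

**Step 11**
Reactants: 15
Product: 17 (1(10)E,4Z,7S,9S)-15-ethoxy-14,15-epoxygermacra-1(10),4,11(13)-trien-9-yl 2-methylpropanoate, via C9 alcohol 16 (not isolated)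
Conditions: Bu4NF, THF, 0 °C; then (iPrCO)2O, Et3N, 4-(dimethylamino)pyridine (cat.), rt
Reagents that add atoms: isobutyric anhydride, CC(C)C(=O)OC(=O)C(C)C
Why: Fluoride cleavage of the silyl ether followed by acylation of the liberated C9 alcohol in the same flask; the stereocentre is not touched.

**Step 12**
Reactants: 17
Product: 18 (1(10)E,4Z,7S,9S)-14-hydroxy-15-oxogermacra-1(10),4,11(13)-trien-9-yl 2-methylpropanoate
Conditions: pyridinium p-toluenesulfonate (cat.), acetone/H2O, rt
Reagents that add atoms: water, O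
Why: Mild acid hydrolysis of the α,β-unsaturated mixed acetal frees O-14 as the alcohol and C15 as the enal, which keeps the two primary oxygens at different oxidation levels.

**Step 13**
Reactants: 19 (R)-4-benzyl-3-propanoyl-1,3-oxazolidin-2-one; 20 acetaldehyde
Product: 22 (R)-4-benzyl-3-[(2R,3S)-3-hydroxy-2-methylbutanoyl]-1,3-oxazolidin-2-one, via Z-boron enolate 21 (not isolated)
Conditions: Bu2BOTf, iPr2NEt, CH2Cl2, −78 °C; 20, −78 to 0 °C; pH 7 buffer/MeOH
Reagents that add atoms: none
Why: Boron-mediated syn-aldol (Evans aldol) through the Z-enolate and a chair transition state; the (R)-benzyl auxiliary sets C2' (R) and C3' (S).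

**Step 14**
Reactants: 22
Product: 23 (R)-4-benzyl-3-[(2R,3S)-2-methyl-3-(triethylsilyloxy)butanoyl]-1,3-oxazolidin-2-one
Conditions: Et3SiCl, imidazole, DMF, 0 °C to rt
Reagents that add atoms: chlorotriethylsilane, CC[Si](CC)(CC)Cl
Why: Silyl ether formation protects the secondary alcohol before carboxyl activation.

**Step 15**
Reactants: 23
Product: 25 (2R,3S)-2-methyl-3-(triethylsilyloxy)butanoic acid, via lithium peroxycarboxylate 24 (not isolated)
Conditions: LiOH, H2O2, THF/H2O, 0 °C; Na2SO3; dil. HCl to pH 4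
Reagents that add atoms: hydrogen peroxide, OO
Why: Hydroperoxide cleavage of the imide at the exocyclic carbonyl followed by sulfite reduction gives the acid and returns the auxiliary without epimerisation at C2'.

**Step 16**
Reactants: 18; 25
Product: 26 (1(10)E,4Z,7S,9S)-9-(2-methylpropanoyloxy)-15-oxogermacra-1(10),4,11(13)-trien-14-yl (2R,3S)-2-methyl-3-(triethylsilyloxy)butanoate
Conditions: dicyclohexylcarbodiimide, 4-(dimethylamino)pyridine (cat.), CH2Cl2, 0 °C
Reagents that add atoms: none
Why: Steglich esterification of the primary allylic alcohol; low temperature and only catalytic nucleophile limit epimerisation at C2' and conjugate-addition isomerisation of the enal.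

**Step 17**
Reactants: 26
Product: 27 (1(10)E,4Z,7S,9S)-12-chloro-9-(2-methylpropanoyloxy)-15-oxogermacra-1(10),4,11(13)-trien-14-yl (2R,3S)-2-methyl-3-(triethylsilyloxy)butanoate
Conditions: Ca(OCl)2, CO2 (solid), CH2Cl2/H2O, 0 °C
Reagents that add atoms: calcium hypochlorite, [Ca+2].[O-]Cl.[O-]Cl
Why: Ene-type allylic chlorination by hypochlorous acid formed in the flask; the isopropenyl group is the only electron-rich alkene, the other two being an enal and an alkene flanked by two allylic esters.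

**Step 18**
Reactants: 27
Product: 28 (1(10)E,4Z,7S,9S)-12-acetoxy-9-(2-methylpropanoyloxy)-15-oxogermacra-1(10),4,11(13)-trien-14-yl (2R,3S)-2-methyl-3-(triethylsilyloxy)butanoate
Conditions: KOAc, 18-crown-6 (cat.), MeCN, 40 °C
Reagents that add atoms: potassium acetate, CC(=O)[O-].[K+]
Why: SN2 displacement of the primary allylic chloride by acetate (SN2 and SN2' give the same product).

**Step 19**
Reactants: 28
Product: 30 (1(10)E,4Z,7S,9S)-12-acetoxy-15-hydroxy-9-(2-methylpropanoyloxy)germacra-1(10),4,11(13)-trien-14-yl (2R,3S)-3-hydroxy-2-methylbutanoate, via triethylsilyl-protected allylic alcohol 29 (not isolated)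
Conditions: NaBH4, CeCl3·7H2O, MeOH, −20 °C; then pyridinium p-toluenesulfonate, 0 °C to rt
Reagents that add atoms: none
Why: Luche 1,2-reduction of the enal to the allylic alcohol, then acid-catalysed methanolysis of the triethylsilyl ether in the same flask; the esters should survive cold methanol.

**Step 20**
Reactants: 30
Product: 31 (1(10)E,4S,5R,7R,9S)-12-acetoxy-4,5-epoxy-15-hydroxy-9-(2-methylpropanoyloxy)germacra-1(10),11(13)-dien-14-yl (2R,3S)-3-hydroxy-2-methylbutanoate (CNP0256542.1)
Conditions: Ti(OiPr)4 (cat.), L-(+)-diethyl tartrate, t-BuOOH, 4 Å molecular sieves, CH2Cl2, −20 °C; non-basic work-up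
Reagents that add atoms: tert-butyl hydroperoxide, CC(C)(C)OO
Why: Sharpless asymmetric epoxidation; titanium binds only the C15 allylic alcohol and L-(+)-tartrate directs oxygen to the alkene face that gives (4S,5R), so the trans-oxirane arises from the ring-E alkene under reagent control.

**Compound list**

1 | (R)-(−)-carvone, (5R)-2-methyl-5-(prop-1-en-2-yl)cyclohex-2-en-1-one | CC1=CC[C@H](CC1=O)C(C)=C | starting material
2 | (1S,5R)-1-ethenyl-2-methyl-5-(prop-1-en-2-yl)cyclohex-2-en-1-ol | CC1=CC[C@H](C[C@]1(O)C=C)C(C)=C | intermediate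
3 | (1S,2S,4R,6S)-2-ethenyl-1-methyl-4-(prop-1-en-2-yl)-7-oxabicyclo[4.1.0]heptan-2-ol | C[C@]12O[C@H]1C[C@H](C[C@]2(O)C=C)C(C)=C | intermediate
4 | (1S,3S,5R)-1-ethenyl-2-methylidene-5-(prop-1-en-2-yl)cyclohexane-1,3-diol | C=C1[C@@H](O)C[C@H](C[C@]1(O)C=C)C(C)=C | intermediate
5 | (1S,3S,5R)-3-(tert-butyldimethylsilyloxy)-1-ethenyl-2-methylidene-5-(prop-1-en-2-yl)cyclohexan-1-ol | C=C1[C@@H](O[Si](C)(C)C(C)(C)C)C[C@H](C[C@]1(O)C=C)C(C)=C | intermediate
6 | (3S,4S,6R,8S)-8-(tert-butyldimethylsilyloxy)-4-ethenyl-6-(prop-1-en-2-yl)-1-oxaspiro[2.5]octan-4-ol | C1O[C@]12[C@@H](O[Si](C)(C)C(C)(C)C)C[C@H](C[C@]2(O)C=C)C(C)=C | intermediate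
7 | (2S,3S,5R)-3-(tert-butyldimethylsilyloxy)-2-ethenyl-2-(hydroxymethyl)-5-(prop-1-en-2-yl)cyclohexan-1-one | OC[C@@]1(C=C)[C@@H](O[Si](C)(C)C(C)(C)C)C[C@H](CC1=O)C(C)=C | intermediate
8 | 2-bromoacrolein diethyl acetal (2-bromo-3,3-diethoxyprop-1-ene) | C=C(Br)C(OCC)OCC | starting material
9 | (2S,3S,5R)-2-{[(2-bromo-1-ethoxyprop-2-en-1-yl)oxy]methyl}-3-(tert-butyldimethylsilyloxy)-2-ethenyl-5-(prop-1-en-2-yl)cyclohexan-1-one (both acetal epimers) | C=C(Br)C(OCC)OC[C@@]1(C=C)[C@@H](O[Si](C)(C)C(C)(C)C)C[C@H](CC1=O)C(C)=C | intermediate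
10 | alkenylchromium dichloride derived from 9 (trivalent chromium on C4 in place of bromine) | C=C([Cr](Cl)Cl)C(OCC)OC[C@@]1(C=C)[C@@H](O[Si](C)(C)C(C)(C)C)C[C@H](CC1=O)C(C)=C | intermediate
11 | (4aS,6R,8S,8aS)-8-(tert-butyldimethylsilyloxy)-3-ethoxy-8a-ethenyl-4-methylidene-6-(prop-1-en-2-yl)octahydro-1H-isochromen-4a-ol (C3 both epimers) | C=C1C(OCC)OC[C@@]2(C=C)[C@@H](O[Si](C)(C)C(C)(C)C)C[C@H](C[C@@]12O)C(C)=C | intermediate
12 | potassium alkoxide of 11 | C=C1C(OCC)OC[C@@]2(C=C)[C@@H](O[Si](C)(C)C(C)(C)C)C[C@H](C[C@@]12[O-])C(C)=C.[K+] | intermediate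
13 | potassium (1(10)E,4E,7R,9S)-9-(tert-butyldimethylsilyloxy)-15-ethoxy-14,15-epoxygermacra-1(10),4,11(13)-trien-5-olate (C14–O–C15 ether bridge) | C=C(C)[C@@H]1C[C@H](O[Si](C)(C)C(C)(C)C)/C2=C/CC/C(C(OCC)OC2)=C([O-])/C1.[K+] | intermediate
14 | (1(10)E,4E,7R,9S)-9-(tert-butyldimethylsilyloxy)-15-ethoxy-14,15-epoxygermacra-1(10),4,11(13)-trien-5-yl trifluoromethanesulfonate | C=C(C)[C@@H]1C[C@H](O[Si](C)(C)C(C)(C)C)/C2=C/CC/C(C(OCC)OC2)=C(OS(=O)(=O)C(F)(F)F)/C1 | intermediate
15 | (1(10)E,4Z,7S,9S)-9-(tert-butyldimethylsilyloxy)-15-ethoxy-14,15-epoxygermacra-1(10),4,11(13)-triene | C=C(C)[C@@H]1C[C@H](O[Si](C)(C)C(C)(C)C)/C2=C/CC/C(C(OCC)OC2)=C/C1 | intermediate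
16 | (1(10)E,4Z,7S,9S)-15-ethoxy-14,15-epoxygermacra-1(10),4,11(13)-trien-9-ol | C=C(C)[C@@H]1C[C@H](O)/C2=C/CC/C(C(OCC)OC2)=C/C1 | intermediate
17 | (1(10)E,4Z,7S,9S)-15-ethoxy-14,15-epoxygermacra-1(10),4,11(13)-trien-9-yl 2-methylpropanoate | C=C(C)[C@@H]1C[C@H](OC(=O)C(C)C)/C2=C/CC/C(C(OCC)OC2)=C/C1 | intermediate
18 | (1(10)E,4Z,7S,9S)-14-hydroxy-15-oxogermacra-1(10),4,11(13)-trien-9-yl 2-methylpropanoate | C=C(C)[C@@H]1C[C@H](OC(=O)C(C)C)/C(CO)=C/CC/C(C=O)=C/C1 | intermediate
19 | (R)-4-benzyl-3-propanoyl-1,3-oxazolidin-2-one | CCC(=O)N1[C@H](Cc2ccccc2)COC1=O | starting material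
20 | acetaldehyde | CC=O | starting material
21 | dibutylboron Z-enolate of 19 | C/C=C(\OB(CCCC)CCCC)N1[C@H](Cc2ccccc2)COC1=O | intermediate
22 | (R)-4-benzyl-3-[(2R,3S)-3-hydroxy-2-methylbutanoyl]-1,3-oxazolidin-2-one | O=C([C@H](C)[C@H](C)O)N1[C@H](Cc2ccccc2)COC1=O | intermediate
23 | (R)-4-benzyl-3-[(2R,3S)-2-methyl-3-(triethylsilyloxy)butanoyl]-1,3-oxazolidin-2-one | O=C([C@H](C)[C@H](C)O[Si](CC)(CC)CC)N1[C@H](Cc2ccccc2)COC1=O | intermediate
24 | lithium (2R,3S)-2-methyl-3-(triethylsilyloxy)butaneperoxoate | [Li+].[O-]OC(=O)[C@H](C)[C@H](C)O[Si](CC)(CC)CC | intermediate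
25 | (2R,3S)-2-methyl-3-(triethylsilyloxy)butanoic acid | OC(=O)[C@H](C)[C@H](C)O[Si](CC)(CC)CC | intermediate
26 | (1(10)E,4Z,7S,9S)-9-(2-methylpropanoyloxy)-15-oxogermacra-1(10),4,11(13)-trien-14-yl (2R,3S)-2-methyl-3-(triethylsilyloxy)butanoate | C=C(C)[C@@H]1C[C@H](OC(=O)C(C)C)/C(COC(=O)[C@H](C)[C@H](C)O[Si](CC)(CC)CC)=C/CC/C(C=O)=C/C1 | intermediate
27 | 12-chloro derivative of 26 | C=C(CCl)[C@@H]1C[C@H](OC(=O)C(C)C)/C(COC(=O)[C@H](C)[C@H](C)O[Si](CC)(CC)CC)=C/CC/C(C=O)=C/C1 | intermediate
28 | 12-acetoxy derivative of 26 | C=C(COC(C)=O)[C@@H]1C[C@H](OC(=O)C(C)C)/C(COC(=O)[C@H](C)[C@H](C)O[Si](CC)(CC)CC)=C/CC/C(C=O)=C/C1 | intermediate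
29 | (1(10)E,4Z,7S,9S)-12-acetoxy-15-hydroxy-9-(2-methylpropanoyloxy)germacra-1(10),4,11(13)-trien-14-yl (2R,3S)-2-methyl-3-(triethylsilyloxy)butanoate | C=C(COC(C)=O)[C@@H]1C[C@H](OC(=O)C(C)C)/C(COC(=O)[C@H](C)[C@H](C)O[Si](CC)(CC)CC)=C/CC/C(CO)=C/C1 | intermediate
30 | (1(10)E,4Z,7S,9S)-12-acetoxy-15-hydroxy-9-(2-methylpropanoyloxy)germacra-1(10),4,11(13)-trien-14-yl (2R,3S)-3-hydroxy-2-methylbutanoate | C=C(COC(C)=O)[C@@H]1C[C@H](OC(=O)C(C)C)/C(COC(=O)[C@H](C)[C@H](C)O)=C/CC/C(CO)=C/C1 | intermediate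
31 | CNP0256542.1, (1(10)E,4S,5R,7R,9S)-12-acetoxy-4,5-epoxy-15-hydroxy-9-(2-methylpropanoyloxy)germacra-1(10),11(13)-dien-14-yl (2R,3S)-3-hydroxy-2-methylbutanoate | C=C(COC(C)=O)[C@@H]1C[C@H](OC(=O)C(C)C)/C(COC(=O)[C@H](C)[C@H](C)O)=C/CC[C@@]2(CO)O[C@@H]2C1 | target

**Step count and risks**

Total steps: 20. Longest linear sequence: 17 (steps 1–12 and 16–20 from 1); the side chain (steps 13–15) joins at step 16.

Steps most likely to fail:

1. Step 9. The potassium enolate may lose an alkoxide from C15 (β-elimination) or exchange protons before O-sulfonylation, which would erase the C4=C5 geometry; tight ion pairing could also slow the rearrangement. Fallback (sets out from 11, comes back at 14): 11 is silylated with 1-(trimethylsilyl)imidazole to the trimethylsilyl ether of 11 F1. Heating in toluene (sealed tube, about 180 °C) effects the neutral siloxy-Cope shift and gives the ring-expanded trimethylsilyl enol ether F2 without any free enolate. MeLi in THF at −78 to 0 °C then releases the lithium enolate F3 in the cold, and PhNTf2 converts it into 14.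

2. Step 17. Electrophilic chlorine may also attack the C1=C10 alkene, or the aldehyde may be oxidised, so the chemoselectivity of the late allylic chlorination may be insufficient. Fallback (sets out from 26, comes back at 28): SeO2 (cat.) with t-BuOOH in CH2Cl2 hydroxylates the isopropenyl methyl group by an ene reaction and [2,3] shift to give the C12 alcohol F4, which is acetylated with Ac2O and pyridine to 28.

3. Step 8. Addition of the alkenylchromium species to the hindered, enolisable ketone may be slow, with protodehalogenation competing. Fallback (sets out from 7, comes back at 11): transacetalisation of 7 with 3,3-diethoxyprop-1-yne (pyridinium p-toluenesulfonate) gives the propargylic mixed acetal F5. SmI2 with HMPA and t-BuOH in THF then forms the ketyl radical, which closes 6-exo-dig onto the alkyne; reduction and protonation of the alkenyl radical give 11 with the same forced cis ring fusion.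

**Further compounds**

F1 | step 9 | (4aS,6R,8S,8aS)-8-(tert-butyldimethylsilyloxy)-3-ethoxy-8a-ethenyl-4-methylidene-6-(prop-1-en-2-yl)-4a-(trimethylsilyloxy)octahydro-1H-isochromene | C=C1C(OCC)OC[C@@]2(C=C)[C@@H](O[Si](C)(C)C(C)(C)C)C[C@H](C[C@@]12O[Si](C)(C)C)C(C)=C
F2 | step 9 | (1(10)E,4E,7R,9S)-9-(tert-butyldimethylsilyloxy)-15-ethoxy-14,15-epoxy-5-(trimethylsilyloxy)germacra-1(10),4,11(13)-triene | C=C(C)[C@@H]1C[C@H](O[Si](C)(C)C(C)(C)C)/C2=C/CC/C(C(OCC)OC2)=C(O[Si](C)(C)C)/C1
F3 | step 9 | lithium (1(10)E,4E,7R,9S)-9-(tert-butyldimethylsilyloxy)-15-ethoxy-14,15-epoxygermacra-1(10),4,11(13)-trien-5-olate | C=C(C)[C@@H]1C[C@H](O[Si](C)(C)C(C)(C)C)/C2=C/CC/C(C(OCC)OC2)=C([O-])/C1.[Li+]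
F4 | step 17 | (1(10)E,4Z,7S,9S)-12-hydroxy-9-(2-methylpropanoyloxy)-15-oxogermacra-1(10),4,11(13)-trien-14-yl (2R,3S)-2-methyl-3-(triethylsilyloxy)butanoate | C=C(CO)[C@@H]1C[C@H](OC(=O)C(C)C)/C(COC(=O)[C@H](C)[C@H](C)O[Si](CC)(CC)CC)=C/CC/C(C=O)=C/C1
F5 | step 8 | (2S,3S,5R)-3-(tert-butyldimethylsilyloxy)-2-ethenyl-2-{[(1-ethoxyprop-2-yn-1-yl)oxy]methyl}-5-(prop-1-en-2-yl)cyclohexan-1-one | C#CC(OCC)OC[C@@]1(C=C)[C@@H](O[Si](C)(C)C(C)(C)C)C[C@H](CC1=O)C(C)=C
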